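The numbers in the tables were computed for an exercise; scatter was added.

The hunch of order one in partner should be dropped, and the orders should be read at equal conversion, not at equal time.

| setting | amber | grey | flask |
|---|---|---|---|
| left-handed substrate | 0.25 M | 0.25 M | 0.25 M |
| right-handed substrate | 0.25 M | 0.25 M | 0.25 M |
| partner | 0.28 M | 0.44 M | 0.200 M |
| free catalyst | 18 mM | 18 mM | 18 mM |
| remark | run made earlier | run made earlier |  |

- amber (time / min: left-handed product / %, left-handed substrate / %): 15.0: 32.0, 17.0; 30.0: 32.3, 17.6; 50.0: 32.4, 16.7; 60.0: 32.1, 16.9; 80.0: 32.3, 17.0
- grey (time / min: left-handed product / %, left-handed substrate / %): 15.0: 46.8, 3.3; 30.0: 46.8, 3.4; 50.0: 45.9, 3.6; 60.0: 46.4, 3.6; 80.0: 46.4, 3.5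

(each reading ± 0.3 percentage points)

- free catalyst is single-handed; left-handed substrate and right-handed substrate are mirror images of each other, charged as a racemate, each of them at the stated concentration
- the numbers in the tables scatter by 0.3 percentage points (one standard deviation)
- steps thought possible: free catalyst + left-handed substrate <-> catalyst intermediate A; partner + catalyst intermediate B -> free catalyst + right-handed product; partner + free catalyst -> spent catalyst; partner + catalyst intermediate A -> free catalyst + left-handed product; partner -> decomposed reagent; free catalyst + right-handed substrate <-> catalyst intermediate B
- what is bound to the catalyst counts as converted
- no earlier run changes the charge of free catalyst; that part of a forecast is a guess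

1. apparent order in partner when 20% of the left-handed substrate and right-handed substrate together are converted (percent change of the rate of making left-handed product for one percent more partner charged)
2. apparent order in free catalyst when 20% of the left-handed substrate and right-handed substrate together are converted (percent change of the rate of making left-handed product for one percent more free catalyst charged)

The amber run stands still by 15.0 min at 32.0% left-handed product with 17.0% left-handed substrate unused, while the grey run, with more partner, reaches 46.8%, so partner is the limiting reagent. Left-handed product forms from partner and catalyst intermediate A, so its rate carries the partner concentration of that moment. At the mark of 20% in the flask, 0.100 M counts as converted. My reckoning takes the whole catalyst charge as bound there, having cost no partner. That gives L, the partner left at the mark, 0.118 M. More partner charged raises L by the same amount, so the order in partner is about the charge over L, 1.69; for the amber charge the same reckoning gives 1.41. More catalyst spares partner, so the order in free catalyst is about 1.15.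

The forecast, with "Partner left is about 0.11 M", gives 1.9 (1.7 to 2.25) and 1.2 (1.05 to 1.45), its order in partner standing above mine.

The flask gives 1.9 and 1.2.

    free catalyst + left-handed substrate ⇌ catalyst intermediate A (K = 28.0 /M, k = 1100 /M/min)
    partner + catalyst intermediate B → free catalyst + right-handed product (k = 97.0 /M/min)
    partner + free catalyst → spent catalyst (k = 1.70 /M/min)
    partner + catalyst intermediate A → free catalyst + left-handed product (k = 220 /M/min)
    partner → decomposed reagent (k = 0.0530 /min)
    free catalyst + right-handed substrate ⇌ catalyst intermediate B (K = 68.0 /M, k = 380 /M/min)

The flask's order in partner stands above the charge over L by 0.210. The largest single effect on that order in the flask comes from the turning of partner + catalyst intermediate B into free catalyst + right-handed product: in the run with this step taken away, the order in partner drops to 1.2. In that run the rate at the mark, actually 0.161 M/min at 0.230 min, becomes 0.386 of its actual value.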